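I start from the dissolved gas.

| flask | substrate | gas phase | remark | time |
|---|---|---|---|---|
| Friday's | 10 mM | 1.3 mM (held) | run made earlier |  |
| Thursday's | 15 mM | 1.3 mM (held) | run made earlier |  |
| flask | 20 mM | 1.3 mM (held) |  | 1.0 h |

| run | time / min | product / % |
|---|---|---|
| Friday's | 6.00 | 55.3 |
| Friday's | 15.0 | 82.3 |
| Friday's | 30.0 | 88.9 |
| Friday's | 50.0 | 89.8 |
| Thursday's | 4.00 | 43.5 |
| Thursday's | 8.00 | 63.5 |
| Thursday's | 20.0 | 86.1 |
| Thursday's | 50.0 | 89.7 |

(each reading ± 1 percentage point)

- at the start none of the gas is dissolved
- the earlier runs were read with a standard deviation of 1 percentage point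
- candidate steps: gas phase <-> dissolved gas; substrate + dissolved gas <-> product; substrate <-> dormant form

- south-east: doubling the transfer coefficient of the gas phase, all else as stated
- north: doubling the saturation concentration of gas phase, all else as stated

- the product standing at 1.0 h, as a percentage of the substrate charged
- the change that raises the amount of product at 1.0 h, in percent of the substrate charged most ("none" if none brings more than 2 percentage points) (south-east / north / none)
- amount of product at 1.0 h, in percent of the substrate charged, after north

If the dissolved gas stands at one level whatever the charge, the product rises pseudo-first-order in substrate, and the percentage curve is the same for each charge. I test this on two charges. Taking each run's last reading as its plateau, I divide the logarithm of the share of the plateau still missing by the time and drop the sign. Friday's run, with 10 mM, gives 0.159 min⁻¹ from its reading at 6.00 min. Thursday's run, with 15 mM, gives 0.166 min⁻¹ from its reading at 4.00 min.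

Friday's figure is about the same as Thursday's. Put on Thursday's run, it predicts 42.3% against the reading of 43.5%, a gap of 1.2 percentage points where a reading scatters by 1 point. So I keep their mean 0.163 min⁻¹ as k, the approach constant: the rate at which the logarithm of the gap to the plateau falls.

Its time constant is 6.15 min, and 1.0 h holds 9.76 of them. So I reckon that the flask with 20 mM stands at the mean plateau, 89.8%. That plateau means 8.76 parts of product to one of the rest. If that ratio is proportional to the dissolved gas, and north doubles the dissolved gas, the flask with 20 mM reaches 94.6% under north.

The forecast gives 89.8%, chooses north and gives 94.6% after it. Its ground: “So gas transfer is not limiting: dissolved gas stays near saturation and the rate is first order in substrate.”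

The flask gives 89.7%. North brings 4.9 points, more than the 0 points of south-east, and reaches 94.6%.

    gas phase ⇌ dissolved gas, rate k1*(csat - [dissolved gas]) (kL = 79.0 min⁻¹)
    substrate + dissolved gas ⇌ product (K = 9100 M⁻¹, k = 150 M⁻¹ min⁻¹)
    substrate ⇌ dormant form (K = 0.350, k = 0.350 min⁻¹)

At 0.100 h the flask with 20 mM holds 1.29 mM of dissolved gas against a saturation of 1.3 mM, and k gives 56.0% of product where that flask has 55.3%. For the same flask left until 15 min, k gives 82.0%, and that flask stands at 81.1%.

The earlier runs and the new flask are simulated for an exercise.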